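## Retrosynthetic overview

- Locants (target numbering): ring B = C1 (bears the side chain), C2, C3, C4 (bears CH3); ring A = C4a, C5 (OH), C6 (OH), C7 (CO2H), C8, C8a; side chain = C11 (methine), C12–C16 (C15 bears CH3, C16 the free OH), C20 (CH2OAc). Target ⇒ global hydrogenolysis of 26 ⇒ C12–C13 alkyl–alkyl Suzuki–Miyaura coupling of bromide 20 with alkene 24 (C13–C16, C15 from the chiral pool).
- Key disconnection: C1–C2 and C3–C4 are made together by an intramolecular Diels–Alder reaction of an o-quinodimethane (C1=C8a–C4a=C4) with a two-carbon unit (C2–C3). That unit is tethered through silicon to the C12 oxygen and activated by a sulfonyl group; fluoride later removes silicon and sulfonyl together.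
- Enabling feature: C1 and C4 are benzylic carbons on the adjacent ring A atoms C8a and C4a, and C4 carries H and CH3. C4–CH3 is therefore a vinyl group on C4a plus one hydrogen taken from C1: a light-driven 1,5-hydrogen shift of the ortho-alkyl styrene 15 dearomatizes ring A to the E,Z o-quinodimethane, whose inside methyl gives the 1,4-trans relation directly.
- 15 ⇒ lipase desymmetrization (sets C11) of diacetate 9 ⇒ B-alkyl Suzuki–Miyaura coupling of aryl bromide 6 with 2-methylidenepropane-1,3-diyl diacetate 7; 6 ⇒ 2,3,4-trihydroxybenzoic acid 1 (bromination, site-selective triflation, ketal, Stille vinylation).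
- Ring order: ring A is bought; ring B and a temporary oxasilinane ring (C1–C11–C12–O–Si–C2) close together in the key step; the oxasilinane is opened again in the next step.

Key step: step 10

Assumption: lipase hydrolysis of the prochiral diacetate 9 is taken to give the (R)-monoacetate 10; if the enzyme selects the other arm on this substrate, the complementary lipase monoacetylation of the derived diol with vinyl acetate would be used to reach the same enantiomer.

## Route

Step 1
Reactants: 1 2,3,4-trihydroxybenzoic acid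
Product: 2 benzyl 2,3,4-trihydroxybenzoate
Conditions: BnBr, NaHCO3, DMF, 40 °C
Reagents that add atoms: benzyl bromide, BrCc1ccccc1
Why: Carboxylate O-alkylation (SN2); hydrogencarbonate deprotonates only the carboxylic acid, so the three phenols should stay free.

Step 2
Reactants: 2 benzyl 2,3,4-trihydroxybenzoate
Product: 3 benzyl 5-bromo-2,3,4-trihydroxybenzoate
Conditions: N-bromosuccinimide, MeCN, −20 °C
Reagents that add atoms: N-bromosuccinimide, O=C1CCC(=O)N1Br
Why: Electrophilic aromatic bromination; C5 is ortho to the 4-OH and para to the 2-OH, whereas C6 is ortho to the ester, so one bromide is expected.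

Step 3
Reactants: 3 benzyl 5-bromo-2,3,4-trihydroxybenzoate
Product: 4 benzyl 5-bromo-2,3-dihydroxy-4-{[(trifluoromethyl)sulfonyl]oxy}benzoate
Conditions: PhNTf2 (1.0 equiv), Et3N (1.0 equiv), CH2Cl2, −20 to 0 °C
Reagents that add atoms: N-phenylbis(trifluoromethanesulfonimide), O=S(=O)(N(c1ccccc1)S(=O)(=O)C(F)(F)F)C(F)(F)F
Why: Phenol O-sulfonylation with a mild triflyl donor; the 4-OH (para to the ester, ortho to bromine) is the most acidic and should react first, the site selectivity known for O-alkylation of 2,3,4-trihydroxyaryl carbonyl compounds.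

Step 4
Reactants: 4 benzyl 5-bromo-2,3-dihydroxy-4-{[(trifluoromethyl)sulfonyl]oxy}benzoate
Product: 5 benzyl 6-bromo-2,2-diphenyl-7-{[(trifluoromethyl)sulfonyl]oxy}-1,3-benzodioxole-4-carboxylate
Conditions: Ph2C(OMe)2, TsOH (cat.), toluene, 90 °C, removal of MeOH
Reagents that add atoms: dimethoxydiphenylmethane, COC(OC)(c1ccccc1)c1ccccc1
Why: Acid-catalysed transketalization; the only remaining pair of adjacent phenols closes the diphenylmethylene ketal, which should survive base, organometallics and light and is removed by hydrogenolysis at the end.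

Step 5
Reactants: 5 benzyl 6-bromo-2,2-diphenyl-7-{[(trifluoromethyl)sulfonyl]oxy}-1,3-benzodioxole-4-carboxylate
Product: 6 benzyl 6-bromo-7-ethenyl-2,2-diphenyl-1,3-benzodioxole-4-carboxylate
Conditions: Bu3Sn(CH=CH2), PdCl2(PPh3)2 (cat.), LiCl, DMF, 70 °C
Reagents that add atoms: tributyl(ethenyl)stannane, C=C[Sn](CCCC)(CCCC)CCCC
Why: Stille coupling; with PdCl2(PPh3)2 and LiCl in DMF the aryl triflate is expected to react in preference to the aryl bromide, which is kept for step 6.

Step 6
Reactants: 6 benzyl 6-bromo-7-ethenyl-2,2-diphenyl-1,3-benzodioxole-4-carboxylate; 7 2-methylidenepropane-1,3-diyl diacetate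
Product: 9 benzyl 6-[3-(acetyloxy)-2-[(acetyloxy)methyl]propyl]-7-ethenyl-2,2-diphenyl-1,3-benzodioxole-4-carboxylate, via alkylborane 8 (not isolated)
Conditions: 7, 9-BBN-H, THF, 0 °C to rt; then 6, PdCl2(dppf) (dppf = 1,1'-bis(diphenylphosphino)ferrocene) (cat.), K3PO4, DMF, 50 °C
Reagents that add atoms: none
Why: Hydroboration puts boron on the CH2 terminus of the 1,1-disubstituted alkene, and the B-alkyl Suzuki–Miyaura coupling joins that carbon (C1) to C8a; C11 is still prochiral.

Step 7
Reactants: 9 benzyl 6-[3-(acetyloxy)-2-[(acetyloxy)methyl]propyl]-7-ethenyl-2,2-diphenyl-1,3-benzodioxole-4-carboxylate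
Product: 10 benzyl 6-[(2R)-3-(acetyloxy)-2-(hydroxymethyl)propyl]-7-ethenyl-2,2-diphenyl-1,3-benzodioxole-4-carboxylate
Conditions: porcine pancreatic lipase, pH 7 phosphate buffer/i-Pr2O, rt
Reagents that add atoms: none
Why: Enantiotopic-group-selective enzymatic ester hydrolysis of a prochiral 2-substituted propane-1,3-diyl diacetate sets C11 (known for 2-benzyl analogues), and the surviving acetate is the acetate of the target.

Step 8
Reactants: 11 chloro(ethenyl)dimethylsilane; 12 benzenesulfonyl chloride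
Product: 14 chloro(dimethyl)[(E)-2-(phenylsulfonyl)ethenyl]silane, via chlorosulfone adduct 13 (not isolated)
Conditions: CuCl (cat.), MeCN, 100 °C (sealed tube); then Et3N, toluene, 0 °C to rt
Reagents that add atoms: none
Why: Copper-catalysed atom-transfer addition of the sulfonyl chloride to the vinylsilane followed by E1cB loss of HCl should give the E β-silyl vinyl sulfone, the route known for the trimethylsilyl analogue.

Step 9
Reactants: 10 benzyl 6-[(2R)-3-(acetyloxy)-2-(hydroxymethyl)propyl]-7-ethenyl-2,2-diphenyl-1,3-benzodioxole-4-carboxylate; 14 chloro(dimethyl)[(E)-2-(phenylsulfonyl)ethenyl]silane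
Product: 15 benzyl 6-[(2S)-3-(acetyloxy)-2-[({dimethyl[(E)-2-(phenylsulfonyl)ethenyl]silyl}oxy)methyl]propyl]-7-ethenyl-2,2-diphenyl-1,3-benzodioxole-4-carboxylate
Conditions: Et3N, CH2Cl2, −20 °C; used without prolonged chromatography
Reagents that add atoms: none
Why: O-Silylation of the primary alcohol at low temperature (no acetyl migration expected) attaches the two-carbon unit to the arm that will become C12.

Step 10
Reactants: 15 benzyl 6-[(2S)-3-(acetyloxy)-2-[({dimethyl[(E)-2-(phenylsulfonyl)ethenyl]silyl}oxy)methyl]propyl]-7-ethenyl-2,2-diphenyl-1,3-benzodioxole-4-carboxylate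
Product: 17 tricyclic cycloadduct (target numbering: C1 and C2 spanned by C11H(CH2OAc)–C12H2–O–SiMe2 in a trans-fused 1-oxa-2-silacyclohexane; PhSO2 on C3 trans to Si; 4-CH3 trans to the C1–C11 bond; arene as in 15), via o-quinodimethane 16 (not isolated)
Conditions: hν (λ ≥ 300 nm), degassed benzene, 2 mM, 20 °C
Reagents that add atoms: none
Why: Proposed new method: excitation of the twisted 2,6-disubstituted styrene should trigger a 1,5-hydrogen shift from the ortho benzylic CH2 (C1) to the vinyl terminus, which dearomatizes ring A to the o-quinodimethane 16 with the new methyl inside (Z) at C4 and the C11 chain outside (E) at C1; the tethered vinyl sulfone then adds across C1 and C4 in a type 1 intramolecular Diels–Alder reaction. The closest known reaction types are the photochemical 1,5-hydrogen shift of ortho-alkylstyrenes with intermolecular trapping of the o-xylylenes, and the intramolecular photoenolization/Diels–Alder reaction of ortho-alkyl aryl ketones. Ring B closes by the [4+2] cycloaddition itself, and the temporary oxasilinane ring closes in the fused mode through a six-membered chair-like exo tether. C4 is set by the E,Z diene geometry (outside chain, inside methyl, suprafacial addition gives 1,4-trans); C1 is set by C11 through allylic 1,3-strain with C8–H, which holds C11–H in the diene plane so that the tethered arm reaches one face only; C2 and C3 follow from the E dienophile and are erased in step 11. The step needs the cycloaddition to outrun the thermal reverse hydrogen shift, which the activated, tethered dienophile should secure, and any 16 that reverts to 15 is simply re-excited.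

Step 11
Reactants: 17 tricyclic cycloadduct
Product: 18 benzyl (1S,4R)-1-[(2R)-1-(acetyloxy)-3-hydroxypropan-2-yl]-4-methyl-5,6-[(diphenylmethylene)dioxy]-1,4-dihydronaphthalene-7-carboxylate (target numbering)
Conditions: Bu4NF, AcOH (1:1), THF, 0 °C, under argon
Reagents that add atoms: none
Why: Fluoride attack on silicon triggers β-elimination of benzenesulfinate (the known use of β-silyl sulfones as acetylene equivalents) and frees the C12 hydroxyl, while the AcOH buffer should suppress acetyl migration and double-bond isomerization.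

Step 12
Reactants: 18 benzyl (1S,4R)-1-[(2R)-1-(acetyloxy)-3-hydroxypropan-2-yl]-4-methyl-5,6-[(diphenylmethylene)dioxy]-1,4-dihydronaphthalene-7-carboxylate
Product: 19 benzyl (1S,4R)-1-[(2S)-1-(acetyloxy)-3-bromopropan-2-yl]-4-methyl-5,6-[(diphenylmethylene)dioxy]-1,4-dihydronaphthalene-7-carboxylate
Conditions: CBr4, PPh3, CH2Cl2, 0 °C
Reagents that add atoms: tetrabromomethane, BrC(Br)(Br)Br
Why: Appel bromination under neutral conditions converts the primary alcohol at once, which removes the risk of acetyl migration and leaves C11 untouched.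

Step 13
Reactants: 19 benzyl (1S,4R)-1-[(2S)-1-(acetyloxy)-3-bromopropan-2-yl]-4-methyl-5,6-[(diphenylmethylene)dioxy]-1,4-dihydronaphthalene-7-carboxylate
Product: 20 benzyl (1S,4R)-1-[(2S)-1-(acetyloxy)-3-bromopropan-2-yl]-4-methyl-5,6-[(diphenylmethylene)dioxy]-1,2,3,4-tetrahydronaphthalene-7-carboxylate
Conditions: 2-nitrobenzenesulfonohydrazide, Et3N, CH2Cl2, rt
Reagents that add atoms: none
Why: Diimide reduction (concerted syn transfer of H2) saturates the cis-disubstituted C2=C3 bond without the double-bond migration toward C1 or C4 that a metal catalyst could cause.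

Step 14
Reactants: 21 methyl (R)-3-hydroxy-2-methylpropanoate
Product: 22 methyl (R)-3-(benzyloxy)-2-methylpropanoate
Conditions: benzyl 2,2,2-trichloroacetimidate, TfOH (cat.), CH2Cl2/cyclohexane, rt
Reagents that add atoms: benzyl 2,2,2-trichloroacetimidate, N=C(OCc1ccccc1)C(Cl)(Cl)Cl
Why: Acid-catalysed O-benzylation with the trichloroacetimidate avoids base, so the β-hydroxy ester should neither racemize nor eliminate.

Step 15
Reactants: 22 methyl (R)-3-(benzyloxy)-2-methylpropanoate
Product: 24 {[(2S)-2-methylbut-3-en-1-yl]oxy}methylbenzene, via aldehyde 23 (not isolated)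
Conditions: i-Bu2AlH, CH2Cl2, −78 °C; then Ph3P=CH2 (from Ph3PCH3Br and KN(SiMe3)2), THF, −78 °C to rt
Reagents that add atoms: methyltriphenylphosphonium bromide, C[P+](c1ccccc1)(c1ccccc1)c1ccccc1.[Br-]
Why: Partial ester reduction and in situ Wittig methylenation give the terminal alkene without isolating the epimerizable α-methyl aldehyde; C15 comes from the chiral pool.

Step 16
Reactants: 20 benzyl (1S,4R)-1-[(2S)-1-(acetyloxy)-3-bromopropan-2-yl]-4-methyl-5,6-[(diphenylmethylene)dioxy]-1,2,3,4-tetrahydronaphthalene-7-carboxylate; 24 {[(2S)-2-methylbut-3-en-1-yl]oxy}methylbenzene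
Product: 26 benzyl (1S,4R)-1-[(2S,6S)-1-(acetyloxy)-7-(benzyloxy)-6-methylheptan-2-yl]-4-methyl-5,6-[(diphenylmethylene)dioxy]-1,2,3,4-tetrahydronaphthalene-7-carboxylate, via alkylborane 25 (not isolated)
Conditions: 24, 9-BBN-H, THF, rt; then 20, Pd(OAc)2 (cat.), PCy3 (cat.), K3PO4·H2O, THF, rt
Reagents that add atoms: none
Why: Anti-Markovnikov hydroboration followed by alkyl–alkyl Suzuki–Miyaura coupling with the electron-rich bulky phosphine (conditions that tolerate esters and suppress β-hydride elimination) forms C12–C13.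

Step 17
Reactants: 26 benzyl (1S,4R)-1-[(2S,6S)-1-(acetyloxy)-7-(benzyloxy)-6-methylheptan-2-yl]-4-methyl-5,6-[(diphenylmethylene)dioxy]-1,2,3,4-tetrahydronaphthalene-7-carboxylate
Product: 27 (5R,8S)-8-[(2S,6S)-1-(acetyloxy)-7-hydroxy-6-methylheptan-2-yl]-3,4-dihydroxy-5-methyl-5,6,7,8-tetrahydronaphthalene-2-carboxylic acid (CNP0191669.1)
Conditions: H2 (1 atm), palladium on carbon (Pd/C), EtOAc, rt, under exclusion of air on work-up
Reagents that add atoms: none
Why: Hydrogenolysis cleaves the benzyl ether, the benzyl ester and the diphenylmethylene ketal in one operation and should leave the alkyl acetate and all four stereocentres untouched.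

## Compound list

1 | 2,3,4-trihydroxybenzoic acid | OC(=O)c1ccc(O)c(O)c1O | starting material
2 | benzyl 2,3,4-trihydroxybenzoate | O=C(OCc1ccccc1)c1ccc(O)c(O)c1O | intermediate
3 | benzyl 5-bromo-2,3,4-trihydroxybenzoate | O=C(OCc1ccccc1)c1cc(Br)c(O)c(O)c1O | intermediate
4 | benzyl 5-bromo-2,3-dihydroxy-4-{[(trifluoromethyl)sulfonyl]oxy}benzoate | O=C(OCc1ccccc1)c1cc(Br)c(OS(=O)(=O)C(F)(F)F)c(O)c1O | intermediate
5 | benzyl 6-bromo-2,2-diphenyl-7-{[(trifluoromethyl)sulfonyl]oxy}-1,3-benzodioxole-4-carboxylate | O=C(OCc1ccccc1)c1cc(Br)c(OS(=O)(=O)C(F)(F)F)c2OC(c3ccccc3)(c3ccccc3)Oc12 | intermediate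
6 | benzyl 6-bromo-7-ethenyl-2,2-diphenyl-1,3-benzodioxole-4-carboxylate | O=C(OCc1ccccc1)c1cc(Br)c(C=C)c2OC(c3ccccc3)(c3ccccc3)Oc12 | intermediate
7 | 2-methylidenepropane-1,3-diyl diacetate | CC(=O)OCC(=C)COC(C)=O | starting material
8 | 2-[(9-borabicyclo[3.3.1]nonan-9-yl)methyl]propane-1,3-diyl diacetate | CC(=O)OCC(COC(C)=O)CB1C2CCCC1CCC2 | intermediate (not isolated)
9 | benzyl 6-[3-(acetyloxy)-2-[(acetyloxy)methyl]propyl]-7-ethenyl-2,2-diphenyl-1,3-benzodioxole-4-carboxylate | CC(=O)OCC(COC(C)=O)Cc1cc(C(=O)OCc2ccccc2)c2OC(c3ccccc3)(c3ccccc3)Oc2c1C=C | intermediate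
10 | benzyl 6-[(2R)-3-(acetyloxy)-2-(hydroxymethyl)propyl]-7-ethenyl-2,2-diphenyl-1,3-benzodioxole-4-carboxylate | CC(=O)OC[C@@H](CO)Cc1cc(C(=O)OCc2ccccc2)c2OC(c3ccccc3)(c3ccccc3)Oc2c1C=C | intermediate
11 | chloro(ethenyl)dimethylsilane | C=C[Si](C)(C)Cl | starting material
12 | benzenesulfonyl chloride | O=S(=O)(Cl)c1ccccc1 | starting material
13 | chloro[1-chloro-2-(phenylsulfonyl)ethyl]dimethylsilane | C[Si](C)(Cl)C(Cl)CS(=O)(=O)c1ccccc1 | intermediate (not isolated)
14 | chloro(dimethyl)[(E)-2-(phenylsulfonyl)ethenyl]silane | C[Si](C)(Cl)/C=C/S(=O)(=O)c1ccccc1 | intermediate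
15 | benzyl 6-[(2S)-3-(acetyloxy)-2-[({dimethyl[(E)-2-(phenylsulfonyl)ethenyl]silyl}oxy)methyl]propyl]-7-ethenyl-2,2-diphenyl-1,3-benzodioxole-4-carboxylate | CC(=O)OC[C@@H](CO[Si](C)(C)/C=C/S(=O)(=O)c1ccccc1)Cc1cc(C(=O)OCc2ccccc2)c2OC(c3ccccc3)(c3ccccc3)Oc2c1C=C | intermediate
16 | o-quinodimethane from 15 (C1=C8a with the C11 chain outside, C4=C4a with the new methyl inside) | C/C=C1\C(=C\[C@@H](COC(C)=O)CO[Si](C)(C)/C=C/S(=O)(=O)c2ccccc2)C=C(C(=O)OCc2ccccc2)C2=C1OC(c1ccccc1)(c1ccccc1)O2 | intermediate (not isolated)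
17 | tricyclic cycloadduct (C1/C2 spanned by C11H(CH2OAc)–C12H2–O–SiMe2, trans-fused; 3-PhSO2 trans to Si; 4-CH3 trans to the C1–C11 bond) | CC(=O)OC[C@H]1CO[Si](C)(C)[C@H]2[C@H](S(=O)(=O)c3ccccc3)[C@@H](C)c3c4OC(c5ccccc5)(c5ccccc5)Oc4c(C(=O)OCc4ccccc4)cc3[C@H]12 | intermediate
18 | benzyl (1S,4R)-1-[(2R)-1-(acetyloxy)-3-hydroxypropan-2-yl]-4-methyl-5,6-[(diphenylmethylene)dioxy]-1,4-dihydronaphthalene-7-carboxylate | CC(=O)OC[C@@H](CO)[C@@H]1C=C[C@@H](C)c2c1cc(C(=O)OCc1ccccc1)c1OC(c3ccccc3)(c3ccccc3)Oc21 | intermediate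
19 | benzyl (1S,4R)-1-[(2S)-1-(acetyloxy)-3-bromopropan-2-yl]-4-methyl-5,6-[(diphenylmethylene)dioxy]-1,4-dihydronaphthalene-7-carboxylate | CC(=O)OC[C@@H](CBr)[C@@H]1C=C[C@@H](C)c2c1cc(C(=O)OCc1ccccc1)c1OC(c3ccccc3)(c3ccccc3)Oc21 | intermediate
20 | benzyl (1S,4R)-1-[(2S)-1-(acetyloxy)-3-bromopropan-2-yl]-4-methyl-5,6-[(diphenylmethylene)dioxy]-1,2,3,4-tetrahydronaphthalene-7-carboxylate | CC(=O)OC[C@@H](CBr)[C@@H]1CC[C@@H](C)c2c1cc(C(=O)OCc1ccccc1)c1OC(c3ccccc3)(c3ccccc3)Oc21 | intermediate
21 | methyl (R)-3-hydroxy-2-methylpropanoate | COC(=O)[C@H](C)CO | starting material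
22 | methyl (R)-3-(benzyloxy)-2-methylpropanoate | COC(=O)[C@H](C)COCc1ccccc1 | intermediate
23 | (R)-3-(benzyloxy)-2-methylpropanal | O=C[C@H](C)COCc1ccccc1 | intermediate (not isolated)
24 | {[(2S)-2-methylbut-3-en-1-yl]oxy}methylbenzene | C=C[C@H](C)COCc1ccccc1 | intermediate
25 | 9-[(3S)-4-(benzyloxy)-3-methylbutyl]-9-borabicyclo[3.3.1]nonane | B1(CC[C@H](C)COCc2ccccc2)C2CCCC1CCC2 | intermediate (not isolated)
26 | benzyl (1S,4R)-1-[(2S,6S)-1-(acetyloxy)-7-(benzyloxy)-6-methylheptan-2-yl]-4-methyl-5,6-[(diphenylmethylene)dioxy]-1,2,3,4-tetrahydronaphthalene-7-carboxylate | CC(=O)OC[C@@H](CCC[C@H](C)COCc1ccccc1)[C@@H]1CC[C@@H](C)c2c1cc(C(=O)OCc1ccccc1)c1OC(c3ccccc3)(c3ccccc3)Oc21 | intermediate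
27 | (5R,8S)-8-[(2S,6S)-1-(acetyloxy)-7-hydroxy-6-methylheptan-2-yl]-3,4-dihydroxy-5-methyl-5,6,7,8-tetrahydronaphthalene-2-carboxylic acid | CC(=O)OC[C@@H](CCC[C@H](C)CO)[C@@H]1CC[C@@H](C)c2c1cc(C(=O)O)c(O)c2O | target

## Step count and risks

Total step count: 17. Longest linear sequence: 14 steps (steps 1–7, 9–13, 16, 17).

Steps most likely to fail:

1. Step 10 (Proposed new method). The photochemical hydrogen shift may be inefficient, or the o-quinodimethane 16 may return to 15 (or close to a benzocyclobutene) faster than the tethered sulfone traps it; competing [2+2] photocycloaddition is also possible. The fallback uses the known photoenolization/Diels–Alder reaction and sets out from 10. Wacker oxidation (PdCl2, CuCl, O2, DMF/H2O) of the aryl vinyl group should give the aryl methyl ketone F1, and silylation with 14 as in step 9 the keto silyl ether F2. Irradiation at 365 nm should give the E photoenol, which the tethered vinyl sulfone traps (here in the electronically preferred orientation, sulfonyl carbon to the carbinol carbon C4) to give the tertiary benzylic alcohol F3; C1 is set as in the main route and the C4 hydroxyl is cis to the C1 side chain. Bu4NF/AcOH should give the dihydronaphthalenol F4 and diimide the tetralinol F5. Camphorsulfonic acid in benzene should dehydrate only the tertiary benzylic alcohol to the 3,4-alkene F6. Hydrogenation with [Ir(cod)(PCy3)(py)]PF6, directed by the C12 hydroxyl on the C1 side chain, should deliver hydrogen to C4 from the side-chain face and give the 1,4-trans tetralin alcohol F7. Appel bromination (CBr4, PPh3) of F7 comes back to the route at 20.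

2. Step 16. Oxidative addition into the β-branched primary bromide may be slow, and β-hydride elimination or protodeboronation may take over. The fallback sets out from 20. Displacement with 1-phenyl-1H-tetrazole-5-thiol and K2CO3 should give the sulfide F8, and oxidation with H2O2 and (NH4)6Mo7O24 the sulfone F9. Alkene 24 is converted by hydroboration–oxidation into the alcohol F10 and by oxidation with the periodinane DMP into the aldehyde F11. Julia–Kocienski olefination of F9 with F11 (KN(SiMe3)2 added at −78 °C to the mixture of both, so that the acetate is not attacked) should give the C12=C13 alkene F12 as an E/Z mixture. Diimide reduction as in step 13 comes back to the route at 26.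

3. Step 3. Triflation may take place at the wrong phenol or twice, or the triflyl group may scramble under base. The fallback sets out from 3. O-Allylation (allyl bromide, one equivalent of K2CO3, acetone) at the most acidic 4-OH should give the allyl ether F13, a stable compound that can be purified and whose regiochemistry can be proven. Ketalization as in step 4 gives the ketal F14, and deallylation (Pd(PPh3)4, morpholine) the single free phenol F15. Triflation (Tf2O, pyridine), now without any selectivity demand, comes back to the route at 5.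

Further compounds
F1 | step 10 | benzyl 7-acetyl-6-[(2R)-3-(acetyloxy)-2-(hydroxymethyl)propyl]-2,2-diphenyl-1,3-benzodioxole-4-carboxylate | CC(=O)OC[C@@H](CO)Cc1cc(C(=O)OCc2ccccc2)c2OC(c3ccccc3)(c3ccccc3)Oc2c1C(C)=O
F2 | step 10 | benzyl 7-acetyl-6-[(2S)-3-(acetyloxy)-2-[({dimethyl[(E)-2-(phenylsulfonyl)ethenyl]silyl}oxy)methyl]propyl]-2,2-diphenyl-1,3-benzodioxole-4-carboxylate | CC(=O)OC[C@@H](CO[Si](C)(C)/C=C/S(=O)(=O)c1ccccc1)Cc1cc(C(=O)OCc2ccccc2)c2OC(c3ccccc3)(c3ccccc3)Oc2c1C(C)=O
F3 | step 10 | photoenol cycloadduct (as 17, but C4 bears CH3 and OH, the OH cis to the C1–C11 bond) | CC(=O)OC[C@H]1CO[Si](C)(C)[C@H]2[C@H](S(=O)(=O)c3ccccc3)[C@](C)(O)c3c4OC(c5ccccc5)(c5ccccc5)Oc4c(C(=O)OCc4ccccc4)cc3[C@H]12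
F4 | step 10 | benzyl 1-[(2R)-1-(acetyloxy)-3-hydroxypropan-2-yl]-4-hydroxy-4-methyl-5,6-[(diphenylmethylene)dioxy]-1,4-dihydronaphthalene-7-carboxylate (4-OH cis to the side chain) | CC(=O)OC[C@@H](CO)[C@@H]1C=C[C@](C)(O)c2c1cc(C(=O)OCc1ccccc1)c1OC(c3ccccc3)(c3ccccc3)Oc21
F5 | step 10 | benzyl 1-[(2R)-1-(acetyloxy)-3-hydroxypropan-2-yl]-4-hydroxy-4-methyl-5,6-[(diphenylmethylene)dioxy]-1,2,3,4-tetrahydronaphthalene-7-carboxylate (4-OH cis to the side chain) | CC(=O)OC[C@@H](CO)[C@@H]1CC[C@](C)(O)c2c1cc(C(=O)OCc1ccccc1)c1OC(c3ccccc3)(c3ccccc3)Oc21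
F6 | step 10 | benzyl (1S)-1-[(2R)-1-(acetyloxy)-3-hydroxypropan-2-yl]-4-methyl-5,6-[(diphenylmethylene)dioxy]-1,2-dihydronaphthalene-7-carboxylate | CC(=O)OC[C@@H](CO)[C@@H]1CC=C(C)c2c1cc(C(=O)OCc1ccccc1)c1OC(c3ccccc3)(c3ccccc3)Oc21
F7 | step 10 | benzyl (1S,4R)-1-[(2R)-1-(acetyloxy)-3-hydroxypropan-2-yl]-4-methyl-5,6-[(diphenylmethylene)dioxy]-1,2,3,4-tetrahydronaphthalene-7-carboxylate | CC(=O)OC[C@@H](CO)[C@@H]1CC[C@@H](C)c2c1cc(C(=O)OCc1ccccc1)c1OC(c3ccccc3)(c3ccccc3)Oc21
F8 | step 16 | 1-phenyl-1H-tetrazol-5-yl sulfide of 20 (S in place of Br at C12) | CC(=O)OC[C@@H](CSc1nnnn1-c1ccccc1)[C@@H]1CC[C@@H](C)c2c1cc(C(=O)OCc1ccccc1)c1OC(c3ccccc3)(c3ccccc3)Oc21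
F9 | step 16 | 1-phenyl-1H-tetrazol-5-yl sulfone from F8 | CC(=O)OC[C@@H](CS(=O)(=O)c1nnnn1-c1ccccc1)[C@@H]1CC[C@@H](C)c2c1cc(C(=O)OCc1ccccc1)c1OC(c3ccccc3)(c3ccccc3)Oc21
F10 | step 16 | (S)-4-(benzyloxy)-3-methylbutan-1-ol | OCC[C@H](C)COCc1ccccc1
F11 | step 16 | (S)-4-(benzyloxy)-3-methylbutanal | O=CC[C@H](C)COCc1ccccc1
F12 | step 16 | benzyl (1S,4R)-1-[(2S,6S)-1-(acetyloxy)-7-(benzyloxy)-6-methylhept-3-en-2-yl]-4-methyl-5,6-[(diphenylmethylene)dioxy]-1,2,3,4-tetrahydronaphthalene-7-carboxylate (E/Z mixture) | CC(=O)OC[C@@H](C=CC[C@H](C)COCc1ccccc1)[C@@H]1CC[C@@H](C)c2c1cc(C(=O)OCc1ccccc1)c1OC(c3ccccc3)(c3ccccc3)Oc21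
F13 | step 3 | benzyl 5-bromo-2,3-dihydroxy-4-(prop-2-en-1-yloxy)benzoate | O=C(OCc1ccccc1)c1cc(Br)c(OCC=C)c(O)c1O
F14 | step 3 | benzyl 6-bromo-2,2-diphenyl-7-(prop-2-en-1-yloxy)-1,3-benzodioxole-4-carboxylate | O=C(OCc1ccccc1)c1cc(Br)c(OCC=C)c2OC(c3ccccc3)(c3ccccc3)Oc12
F15 | step 3 | benzyl 6-bromo-7-hydroxy-2,2-diphenyl-1,3-benzodioxole-4-carboxylate | O=C(OCc1ccccc1)c1cc(Br)c(O)c2OC(c3ccccc3)(c3ccccc3)Oc12
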